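The synthesis rests on cutting the aryl ether bond O1–C2 of the pyran ring. C2 is benzylic to ring B and sits para to the 4'-OH, so it can become the exocyclic carbon of a p-quinone methide. A chiral phosphoric acid dehydrates the racemic open-chain carbinol, 1-(3,4-dihydroxy-2,5-diprenylphenyl)-3-(2,4-dihydroxyphenyl)propan-1-ol, to this planar intermediate and guides the A-ring 2-OH onto one face of C2. One stereoconvergent operation thus closes the ring, sets the only stereocenter as (S) and releases the unprotected natural product. The carbinol is assembled from a diprenylated aryllithium (double Claisen rearrangement, cross-metathesis) and silylated dihydroumbelliferone.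

Key step: step 9

Remark 1: 7-hydroxychroman-2-one (dihydroumbelliferone) and 4-bromocatechol are taken as catalogue compounds.
Remark 2: the (R)-enantiomer of the catalyst is written for step 9; which enantiomer leads to the (2S)-flavan is to be settled in a pilot run, and the mirror-image catalyst is taken if required.
Abbreviation: TBS = tert-butyldimethylsilyl.

Step 1
Reactants: 1 4-bromobenzene-1,2-diol (4-bromocatechol)
Product: 2 4-bromo-1,2-bis(prop-2-enyloxy)benzene
Conditions: allyl bromide (2.5 equiv), K2CO3 (3 equiv), acetone, reflux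
Reagents that add atoms: allyl bromide, C=CCBr
Why: Williamson O-allylation of both phenoxides (SN2 on allyl bromide); the aryl bromide is inert under these conditions.

Step 2
Reactants: 2 4-bromo-1,2-bis(prop-2-enyloxy)benzene
Product: 3 4-bromo-3,6-di(prop-2-enyl)benzene-1,2-diol
Conditions: N,N-diethylaniline, 195 °C, degassed, Ar
Reagents that add atoms: none
Why: Two consecutive aromatic Claisen [3,3]-rearrangements, in which each allyl group has only one free ortho carbon on its own oxygen (C6 for O1, C3 for O2), should give the 3,6-diallyl pattern without a regiochemical choice.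

Step 3
Reactants: 3 4-bromo-3,6-di(prop-2-enyl)benzene-1,2-diol
Product: 4 1-bromo-3,4-bis(tert-butyldimethylsilyloxy)-2,5-di(prop-2-enyl)benzene
Conditions: TBSCl (3 equiv), imidazole (6 equiv), DMAP (cat.), DMF, 50 °C
Reagents that add atoms: tert-butyldimethylsilyl chloride (TBSCl), CC(C)(C)[Si](C)(C)Cl
Why: Silyl ether formation masks the acidic, oxidation-prone catechol for the metathesis and the organolithium step, with DMAP and gentle heating to overcome the flanking allyl groups.

Step 4
Reactants: 4 1-bromo-3,4-bis(tert-butyldimethylsilyloxy)-2,5-di(prop-2-enyl)benzene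
Product: 5 1-bromo-3,4-bis(tert-butyldimethylsilyloxy)-2,5-bis(3-methylbut-2-enyl)benzene
Conditions: (H2IMes)(PCy3)Cl2Ru=CHPh (5 mol%), 2-methylbut-2-ene/CH2Cl2 (1:1), 40 °C, sealed tube
Reagents that add atoms: 2-methylbut-2-ene, CC=C(C)C
Why: Ruthenium-catalysed olefin cross-metathesis with excess 2-methylbut-2-ene should turn each terminal allyl group into a prenyl group with loss of propene, while the aryl bromide and the silyl ethers stay untouched.

Step 5
Reactants: 6 7-hydroxychroman-2-one (dihydroumbelliferone)
Product: 7 7-(tert-butyldimethylsilyloxy)chroman-2-one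
Conditions: TBSCl (1.2 equiv), imidazole (2.5 equiv), CH2Cl2, 0 °C to rt
Reagents that add atoms: tert-butyldimethylsilyl chloride (TBSCl), CC(C)(C)[Si](C)(C)Cl
Why: Phenol silylation removes the acidic proton that would quench the aryllithium and matches the B-ring protecting groups, so that one fluoride step later frees all three phenols.

Step 6
Reactants: 5 1-bromo-3,4-bis(tert-butyldimethylsilyloxy)-2,5-bis(3-methylbut-2-enyl)benzene; 7 7-(tert-butyldimethylsilyloxy)chroman-2-one
Product: 9 1-[3,4-bis(tert-butyldimethylsilyloxy)-2,5-bis(3-methylbut-2-enyl)phenyl]-3-[2-hydroxy-4-(tert-butyldimethylsilyloxy)phenyl]propan-1-one, via aryllithium 8 (not isolated)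
Conditions: n-BuLi (1.05 equiv), THF, −78 °C; then cannulated into 7 (1.4 equiv), THF, −78 °C; aq. NH4Cl at −78 °C
Reagents that add atoms: none
Why: Bromine–lithium exchange followed by nucleophilic acyl substitution on the aryl-ester lactone, run by inverse addition at −78 °C so that the lithium hemiketalate and the ortho-prenyl hindrance of the resulting ketone should prevent a second addition.

Step 7
Reactants: 9 1-[3,4-bis(tert-butyldimethylsilyloxy)-2,5-bis(3-methylbut-2-enyl)phenyl]-3-[2-hydroxy-4-(tert-butyldimethylsilyloxy)phenyl]propan-1-one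
Product: 10 rac-1-[3,4-bis(tert-butyldimethylsilyloxy)-2,5-bis(3-methylbut-2-enyl)phenyl]-3-[2-hydroxy-4-(tert-butyldimethylsilyloxy)phenyl]propan-1-ol
Conditions: NaBH4 (2 equiv), THF/EtOH (1:1), 0 °C; pH 7 buffer
Reagents that add atoms: none
Why: Borohydride reduction of the aryl ketone; the carbinol centre is deliberately left racemic because step 9 erases and resets it.

Step 8
Reactants: 10 rac-1-[3,4-bis(tert-butyldimethylsilyloxy)-2,5-bis(3-methylbut-2-enyl)phenyl]-3-[2-hydroxy-4-(tert-butyldimethylsilyloxy)phenyl]propan-1-ol
Product: 11 rac-1-[3,4-dihydroxy-2,5-bis(3-methylbut-2-enyl)phenyl]-3-(2,4-dihydroxyphenyl)propan-1-ol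
Conditions: TBAF (3.3 equiv), AcOH (3.3 equiv), THF, 0 °C, Ar; pH 7 buffer work-up; used at once
Reagents that add atoms: none
Why: Fluoride-driven Si–O cleavage frees the three phenols, while acetic acid buffering, low temperature and exclusion of air should keep the p-hydroxybenzylic alcohol from ionising and the catechol from oxidising before the catalyst is present.

Step 9
Reactants: 11 rac-1-[3,4-dihydroxy-2,5-bis(3-methylbut-2-enyl)phenyl]-3-(2,4-dihydroxyphenyl)propan-1-ol
Product: 13 kazinol A, via p-quinone methide 12 (not isolated)
Conditions: (R)-TRIP (10 mol%), 4 Å MS, CH2Cl2 (0.01 M), −20 to 0 °C, Ar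
Reagents that add atoms: none
Why: Proposed new method: the phosphoric acid protonates the carbinol OH while its phosphoryl oxygen takes the proton of the para 4'-OH, so both enantiomers of 11 lose water to the same planar p-quinone methide 12, held in the chiral pocket by hydrogen bonds; the A-ring 2-OH, bound to the same phosphate, then adds to the methide carbon (oxa-1,6-addition) and ring B re-aromatises. The closest known reaction types are chiral phosphoric acid catalysed 1,6-additions to p-quinone methides generated in the flask from racemic p-hydroxybenzyl alcohols and Brønsted acid catalysed enantioconvergent substitutions of racemic benzylic or allylic alcohols by tethered phenols; new here is a δ-alkyl quinone methide without tert-butyl blocking groups, formed from a secondary alkyl aryl carbinol and trapped by a phenol oxygen. The pyran ring closes in the 6-exo-trig mode. The C2 configuration is set by the catalyst through face selection at the methide carbon, made clean by the 2'-prenyl group, which by allylic strain should allow only the E geometry of 12. The step needs O-attack instead of Friedel–Crafts attack or capture of the methide by the 2'-prenyl alkene, intact prenyl groups and no reopening of the product; the six-membered intramolecular delivery of oxygen, the unactivated A-ring carbon C6 (meta to both hydroxyls), the weak acid, low temperature, high dilution and sieves should secure these.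

Compound list
1 | 4-bromobenzene-1,2-diol (4-bromocatechol) | Oc1ccc(Br)cc1O | starting material
2 | 4-bromo-1,2-bis(prop-2-enyloxy)benzene | C=CCOc1ccc(Br)cc1OCC=C | intermediate
3 | 4-bromo-3,6-di(prop-2-enyl)benzene-1,2-diol | C=CCc1cc(Br)c(CC=C)c(O)c1O | intermediate
4 | 1-bromo-3,4-bis(tert-butyldimethylsilyloxy)-2,5-di(prop-2-enyl)benzene | C=CCc1cc(Br)c(CC=C)c(O[Si](C)(C)C(C)(C)C)c1O[Si](C)(C)C(C)(C)C | intermediate
5 | 1-bromo-3,4-bis(tert-butyldimethylsilyloxy)-2,5-bis(3-methylbut-2-enyl)benzene | CC(C)=CCc1cc(Br)c(CC=C(C)C)c(O[Si](C)(C)C(C)(C)C)c1O[Si](C)(C)C(C)(C)C | intermediate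
6 | 7-hydroxychroman-2-one (dihydroumbelliferone) | O=C1CCc2ccc(O)cc2O1 | starting material
7 | 7-(tert-butyldimethylsilyloxy)chroman-2-one | O=C1CCc2ccc(O[Si](C)(C)C(C)(C)C)cc2O1 | intermediate
8 | [3,4-bis(tert-butyldimethylsilyloxy)-2,5-bis(3-methylbut-2-enyl)phenyl]lithium | CC(C)=CCc1cc([Li])c(CC=C(C)C)c(O[Si](C)(C)C(C)(C)C)c1O[Si](C)(C)C(C)(C)C | intermediate
9 | 1-[3,4-bis(tert-butyldimethylsilyloxy)-2,5-bis(3-methylbut-2-enyl)phenyl]-3-[2-hydroxy-4-(tert-butyldimethylsilyloxy)phenyl]propan-1-one | CC(C)=CCc1cc(C(=O)CCc2ccc(O[Si](C)(C)C(C)(C)C)cc2O)c(CC=C(C)C)c(O[Si](C)(C)C(C)(C)C)c1O[Si](C)(C)C(C)(C)C | intermediate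
10 | rac-1-[3,4-bis(tert-butyldimethylsilyloxy)-2,5-bis(3-methylbut-2-enyl)phenyl]-3-[2-hydroxy-4-(tert-butyldimethylsilyloxy)phenyl]propan-1-ol | CC(C)=CCc1cc(C(O)CCc2ccc(O[Si](C)(C)C(C)(C)C)cc2O)c(CC=C(C)C)c(O[Si](C)(C)C(C)(C)C)c1O[Si](C)(C)C(C)(C)C | intermediate
11 | rac-1-[3,4-dihydroxy-2,5-bis(3-methylbut-2-enyl)phenyl]-3-(2,4-dihydroxyphenyl)propan-1-ol | CC(C)=CCc1cc(C(O)CCc2ccc(O)cc2O)c(CC=C(C)C)c(O)c1O | intermediate
12 | (4E)-4-[3-(2,4-dihydroxyphenyl)propylidene]-2-hydroxy-3,6-bis(3-methylbut-2-enyl)cyclohexa-2,5-dien-1-one (p-quinone methide) | CC(C)=CCC1=C/C(=C\CCc2ccc(O)cc2O)C(CC=C(C)C)=C(O)C1=O | intermediate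
13 | kazinol A, 4-[(2S)-7-hydroxychroman-2-yl]-3,6-bis(3-methylbut-2-enyl)benzene-1,2-diol | CC(C)=CCc1cc([C@@H]2CCc3ccc(O)cc3O2)c(CC=C(C)C)c(O)c1O | target

Total step count: 9
Longest linear sequence: 8 steps (steps 1, 2, 3, 4, 6, 7, 8, 9)

Steps most likely to fail

Step 9 (Proposed new method). What may go wrong: weak facial discrimination, because the 3'- and 7-hydroxyls may bind the phosphate unproductively; loss of enantiopurity by reopening of the flavan through the same quinone methide; or capture of the methide by the 2'-prenyl double bond in a Prins-type closure. The fallback uses known chemistry, closes the same O–C bond and sets out from ketone 9. Asymmetric transfer hydrogenation (RuCl(p-cymene)[(R,R)-TsDPEN], HCO2H/Et3N, rt) should give the (1R)-configured tris-silylated carbinol F1, the sense being expected by analogy with simple aryl alkyl ketones. Mitsunobu cyclisation (PPh3, DIAD, THF, 0 °C), in which the A-ring 2-OH displaces the activated benzylic oxygen with inversion, should give the (2S)-tris-silylated flavan F2. The silylated 4'-oxygen cannot form a quinone methide there, which should keep the displacement on the SN2 path. TBAF/AcOH (THF, 0 °C) then removes the three silyl groups, and the route is rejoined at 13.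

Step 8. What may go wrong: uncatalysed ionisation of the freed p-hydroxybenzylic alcohol during fluoride treatment or isolation, which would close the ring without stereocontrol before the catalyst is present, and air oxidation of the catechol. The fallback sets out from ketone 9 and changes the order of events. The silyl groups are removed at the ketone stage (TBAF/AcOH, THF, 0 °C) to give the tetrahydroxy ketone F3, which cannot ionise and can be purified rigorously. NaBH4 (THF/EtOH, 0 °C; pH 7 buffer with a mannitol wash to strip borate from the catechol) should then give the carbinol from a basic, reducing medium. It is taken into step 9 without chromatography, and the route is rejoined at 11.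

Step 6. What may go wrong: collapse of the tetrahedral adduct to the ketone at −78 °C followed by a second addition of the aryllithium, or deprotonation alpha to the lactone carbonyl. The fallback sets out from lactone 7 (with bromide 5) and moves the electrophile to the aldehyde oxidation level. DIBAL-H (CH2Cl2, −78 °C) should give the lactol F4. NaH (THF, 0 °C) opens it to the sodium phenoxide aldehyde F5, to which aryllithium 8 (from 5 and n-BuLi as in step 6) can add only once (THF, −78 °C; aq. NH4Cl). This gives the carbinol directly, so step 7 is no longer needed, and the route is rejoined at 10.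

Further compounds
F1 | step 9 | (1R)-1-[3,4-bis(tert-butyldimethylsilyloxy)-2,5-bis(3-methylbut-2-enyl)phenyl]-3-[2-hydroxy-4-(tert-butyldimethylsilyloxy)phenyl]propan-1-ol | CC(C)=CCc1cc([C@H](O)CCc2ccc(O[Si](C)(C)C(C)(C)C)cc2O)c(CC=C(C)C)c(O[Si](C)(C)C(C)(C)C)c1O[Si](C)(C)C(C)(C)C
F2 | step 9 | (2S)-2-[3,4-bis(tert-butyldimethylsilyloxy)-2,5-bis(3-methylbut-2-enyl)phenyl]-7-(tert-butyldimethylsilyloxy)chroman | CC(C)=CCc1cc([C@@H]2CCc3ccc(O[Si](C)(C)C(C)(C)C)cc3O2)c(CC=C(C)C)c(O[Si](C)(C)C(C)(C)C)c1O[Si](C)(C)C(C)(C)C
F3 | step 8 | 1-[3,4-dihydroxy-2,5-bis(3-methylbut-2-enyl)phenyl]-3-(2,4-dihydroxyphenyl)propan-1-one | CC(C)=CCc1cc(C(=O)CCc2ccc(O)cc2O)c(CC=C(C)C)c(O)c1O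
F4 | step 6 | 7-(tert-butyldimethylsilyloxy)chroman-2-ol | OC1CCc2ccc(O[Si](C)(C)C(C)(C)C)cc2O1
F5 | step 6 | sodium 5-(tert-butyldimethylsilyloxy)-2-(3-oxopropyl)phenolate | [Na+].[O-]c1cc(O[Si](C)(C)C(C)(C)C)ccc1CCC=O
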